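## Retrosynthetic overview
1. Target 10 ⇒ hexamethyl ether 9. Thiolate removes five of the six O‑methyl groups. Ring A stops at the mono‑phenol, and its two OMe groups are equivalent by symmetry.
2. 9 ⇒ aryl bromide 7 + 4‑methoxybenzylzinc chloride 8. A Negishi coupling at the single, unhindered ring‑B C–Br places the benzyl group that electrophilic substitution cannot reach.
3. 7 ⇒ bibenzyl 5 + bis(4‑methoxybenzyl) ether 6. A double Friedel–Crafts benzylation of the only doubly activated ring (ring A) cuts both ring‑A ArCH2–Ar bonds at once.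
4. 5 ⇒ 3,5‑dimethoxystyrene 1 / 9‑BBN 2 + 3‑bromo‑5‑iodoanisole 3, by B‑alkyl Suzuki coupling in which C–I reacts before C–Br.
5. No ring is formed, since all five benzene rings are bought. Rings A and B are joined first, then the two ring‑A anisyl rings are added, then the ring‑B anisyl ring.

Assumption: the target has no stereocentre and no configurationally stable axis, so it is achiral and "single enantiomer" needs no stereocontrol.

## Route

Step 1
Reactants: 1 3,5‑dimethoxystyrene; 2 9‑borabicyclo[3.3.1]nonane (9‑BBN, 0.5 M in THF); 3 1‑bromo‑3‑iodo‑5‑methoxybenzene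
Product: 5 1‑bromo‑3‑[2‑(3,5‑dimethoxyphenyl)ethyl]‑5‑methoxybenzene, via 9‑[2‑(3,5‑dimethoxyphenyl)ethyl]‑9‑BBN 4 (not isolated)
Conditions: 1 (1.0 equiv), 2 (1.05 equiv), THF, 0 °C → rt, 3 h; then 3 (1.05 equiv), PdCl2(dppf)·CH2Cl2 (3 mol %), 3 M aq. NaOH, THF, rt → 40 °C
Reagents that add atoms: none
Why: Anti‑Markovnikov hydroboration of the styrene (>98 % terminal with 9‑BBN) is followed by a B‑alkyl Suzuki–Miyaura coupling, and because oxidative addition into C–I is much faster than into C–Br at ≤40 °C and the borane is limiting, the bromide survives for step 3 (no stereocentre is formed).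

Step 2
Reactants: 5 1‑bromo‑3‑[2‑(3,5‑dimethoxyphenyl)ethyl]‑5‑methoxybenzene; 6 bis(4‑methoxybenzyl) ether
Product: 7 3‑[2‑(3‑bromo‑5‑methoxyphenyl)ethyl]‑1,5‑dimethoxy‑2,4‑bis(4‑methoxybenzyl)benzene
Conditions: 6 (1.1 equiv, added over 2 h), Bi(OTf)3 (5 mol %), MeNO2, rt → 40 °C
Reagents that add atoms: none
Why: In this double Friedel–Crafts benzylation the acid ionises 6 to a 4‑methoxybenzyl cation and 4‑methoxybenzyl alcohol, which ionises in turn, so one molecule of 6 delivers both benzyl groups and loses only water, and both cations go to the positions beside the bridge on ring A (each para to one OMe and ortho to the other) because C4 is shielded between two OMe groups, ring B is deactivated by Br and the anisyl rings are far weaker nucleophiles (no stereocentre is formed).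

Step 3
Reactants: 7 3‑[2‑(3‑bromo‑5‑methoxyphenyl)ethyl]‑1,5‑dimethoxy‑2,4‑bis(4‑methoxybenzyl)benzene; 8 4‑methoxybenzylzinc chloride (0.5 M in THF)
Product: 9 1,5‑dimethoxy‑2,4‑bis(4‑methoxybenzyl)‑3‑{2‑[3‑methoxy‑5‑(4‑methoxybenzyl)phenyl]ethyl}benzene
Conditions: 8 (1.5 equiv), Pd(OAc)2 (2 mol %), SPhos (4 mol %), THF, rt → 40 °C
Reagents that add atoms: none
Why: This Negishi sp2–sp3 cross‑coupling places the benzyl group at a position that is meta to both the OMe and the bridge, using the only C–Br bond, which is unhindered, while the benzylzinc has no β‑hydrogen and the aryl methyl ethers are inert.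

Step 4
Reactants: 9 1,5‑dimethoxy‑2,4‑bis(4‑methoxybenzyl)‑3‑{2‑[3‑methoxy‑5‑(4‑methoxybenzyl)phenyl]ethyl}benzene
Product: 10 3‑{2‑[3‑hydroxy‑5‑(4‑hydroxybenzyl)phenyl]ethyl}‑2,4‑bis(4‑hydroxybenzyl)‑5‑methoxyphenol (target)
Conditions: NaSEt (20 equiv), DMF, 145 °C, Ar, followed by LC‑MS; then cold 1 M HCl
Reagents that add atoms: none
Why: In this SN2 O‑demethylation by thiolate each of the four mono‑methoxy rings loses its only methyl and ring A loses one of its two equivalent methyls, after which the ring‑A phenoxide blocks the second cleavage because the leaving group would be a dianion (the resorcinol dimethyl ether → monomethyl ether selectivity).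

## Compound list
1 | 3,5‑dimethoxystyrene | C=Cc1cc(OC)cc(OC)c1 | starting material
2 | 9‑borabicyclo[3.3.1]nonane (9‑BBN, drawn as monomer) | B1C2CCCC1CCC2 | starting material
3 | 1‑bromo‑3‑iodo‑5‑methoxybenzene | COc1cc(Br)cc(I)c1 | starting material
4 | 9‑[2‑(3,5‑dimethoxyphenyl)ethyl]‑9‑borabicyclo[3.3.1]nonane | COc1cc(CCB2C3CCCC2CCC3)cc(OC)c1 | intermediate (not isolated)
5 | 1‑bromo‑3‑[2‑(3,5‑dimethoxyphenyl)ethyl]‑5‑methoxybenzene | COc1cc(Br)cc(CCc2cc(OC)cc(OC)c2)c1 | intermediate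
6 | bis(4‑methoxybenzyl) ether | COc1ccc(COCc2ccc(OC)cc2)cc1 | starting material
7 | 3‑[2‑(3‑bromo‑5‑methoxyphenyl)ethyl]‑1,5‑dimethoxy‑2,4‑bis(4‑methoxybenzyl)benzene | COc1cc(OC)c(Cc2ccc(OC)cc2)c(CCc2cc(OC)cc(Br)c2)c1Cc1ccc(OC)cc1 | intermediate
8 | 4‑methoxybenzylzinc chloride | COc1ccc(C[Zn]Cl)cc1 | starting material
9 | 1,5‑dimethoxy‑2,4‑bis(4‑methoxybenzyl)‑3‑{2‑[3‑methoxy‑5‑(4‑methoxybenzyl)phenyl]ethyl}benzene | COc1cc(OC)c(Cc2ccc(OC)cc2)c(CCc2cc(OC)cc(Cc3ccc(OC)cc3)c2)c1Cc1ccc(OC)cc1 | intermediate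
10 | 3‑{2‑[3‑hydroxy‑5‑(4‑hydroxybenzyl)phenyl]ethyl}‑2,4‑bis(4‑hydroxybenzyl)‑5‑methoxyphenol (CNP0204120.0, achiral) | COc1cc(O)c(Cc2ccc(O)cc2)c(CCc2cc(O)cc(Cc3ccc(O)cc3)c2)c1Cc1ccc(O)cc1 | target

Total step count: 4. Longest linear sequence: 4.

## Steps most likely to fail, with fallbacks

**Step 2 (double Friedel–Crafts benzylation).** The risks are some attack at C4, a third benzylation, and self‑condensation of the 4‑methoxybenzyl cation, all of which give isomers that are hard to separate.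
The fallback sets out from 5 and comes back at 9, bypassing 7. It fixes the regiochemistry by halogenation and forms all three ArCH2–Ar bonds by cross‑coupling instead of electrophilic substitution. NBS (2.05 equiv, MeCN, 0 °C → rt, dark) brominates the two positions beside the bridge on ring A. This gives 2,4‑dibromo‑3‑[2‑(3‑bromo‑5‑methoxyphenyl)ethyl]‑1,5‑dimethoxybenzene F1. A threefold Negishi coupling of F1 with 8 (4.5 equiv, Pd(OAc)2/SPhos, THF, rt → 60 °C) then replaces all three bromides and gives 9.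

**Step 4 (five‑fold selective demethylation).** The risks are mixtures of partly demethylated products and some over‑demethylation on the large polyanionic substrate.
The fallback sets out from 5 and comes back at 10. It moves the OMe/OH differentiation to a small early intermediate and carries benzyl ethers to the end. NaSEt (5 equiv, DMF, 125 °C) removes one methyl from each ring of 5 and gives 3‑[2‑(3‑bromo‑5‑hydroxyphenyl)ethyl]‑5‑methoxyphenol F2. BnBr/K2CO3 in DMF then gives 1‑(benzyloxy)‑3‑{2‑[3‑(benzyloxy)‑5‑bromophenyl]ethyl}‑5‑methoxybenzene F3. NBS (2.05 equiv, MeCN) converts this into 1‑(benzyloxy)‑2,4‑dibromo‑3‑{2‑[3‑(benzyloxy)‑5‑bromophenyl]ethyl}‑5‑methoxybenzene F4. Zinc dust/LiCl insertion into commercial 4‑(benzyloxy)benzyl chloride in THF gives 4‑(benzyloxy)benzylzinc chloride F5. This reagent couples three times with F4 (Pd(OAc)2/SPhos, THF, 60 °C) to give 1‑(benzyloxy)‑2,4‑bis[4‑(benzyloxy)benzyl]‑3‑(2‑{3‑(benzyloxy)‑5‑[4‑(benzyloxy)benzyl]phenyl}ethyl)‑5‑methoxybenzene F6. Hydrogenolysis (H2, Pd/C, EtOAc/MeOH) removes all five benzyl groups, leaves the methyl ether untouched, and gives 10.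

**Step 1 (B‑alkyl Suzuki).** The risks are loss of I/Br chemoselectivity and protodeboronation.
The fallback sets out from 1 and 3 and comes back at 5. A ligand‑free Jeffery–Heck reaction of 1 with 3 (Pd(OAc)2, n‑Bu4NCl, K2CO3, DMF, 60 °C) engages only the iodide. It gives (E)‑1‑bromo‑3‑[2‑(3,5‑dimethoxyphenyl)ethenyl]‑5‑methoxybenzene F7. Diimide reduction (TsNHNH2, NaOAc, THF/H2O, reflux) then saturates the alkene without touching the C–Br bond and gives 5.

## Further compounds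
F1 | step 2 | 2,4‑dibromo‑3‑[2‑(3‑bromo‑5‑methoxyphenyl)ethyl]‑1,5‑dimethoxybenzene | COc1cc(OC)c(Br)c(CCc2cc(Br)cc(OC)c2)c1Br
F2 | step 4 | 3‑[2‑(3‑bromo‑5‑hydroxyphenyl)ethyl]‑5‑methoxyphenol | COc1cc(O)cc(CCc2cc(O)cc(Br)c2)c1
F3 | step 4 | 1‑(benzyloxy)‑3‑{2‑[3‑(benzyloxy)‑5‑bromophenyl]ethyl}‑5‑methoxybenzene | COc1cc(OCc2ccccc2)cc(CCc2cc(OCc3ccccc3)cc(Br)c2)c1
F4 | step 4 | 1‑(benzyloxy)‑2,4‑dibromo‑3‑{2‑[3‑(benzyloxy)‑5‑bromophenyl]ethyl}‑5‑methoxybenzene | COc1cc(OCc2ccccc2)c(Br)c(CCc2cc(OCc3ccccc3)cc(Br)c2)c1Br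
F5 | step 4 | 4‑(benzyloxy)benzylzinc chloride | Cl[Zn]Cc1ccc(OCc2ccccc2)cc1
F6 | step 4 | 1‑(benzyloxy)‑2,4‑bis[4‑(benzyloxy)benzyl]‑3‑(2‑{3‑(benzyloxy)‑5‑[4‑(benzyloxy)benzyl]phenyl}ethyl)‑5‑methoxybenzene | COc1cc(OCc2ccccc2)c(Cc2ccc(OCc3ccccc3)cc2)c(CCc2cc(OCc3ccccc3)cc(Cc3ccc(OCc4ccccc4)cc3)c2)c1Cc1ccc(OCc2ccccc2)cc1
F7 | step 1 | (E)‑1‑bromo‑3‑[2‑(3,5‑dimethoxyphenyl)ethenyl]‑5‑methoxybenzene | COc1cc(Br)cc(/C=C/c2cc(OC)cc(OC)c2)c1
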